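**Retrosynthetic overview**

1. Skeleton locants: cyclopentanone C1 (quaternary, Me), C2 (C=O), C3, C4 (i-Pr), C5 (C–OH); seven-membered ring C5, C6, C7, C8 (=C–Me), C9 (=CH), C10 (O-anisoyl), back to C1.
2. Feature: the C5 oxygen and the C8 methyl sit on two carbons joined through C6–C7, which is the pattern of the two α-carbons of 2-methylfuran; C9–C10(O)–C1 is an oxyallyl unit and C2–C3–C4 a three-atom tether between them.
3. Target ⇐ C2 oxidation, C10 anisoylation and C5-OH-directed anti reduction of the C10 enone ⇐ β-elimination opening of the C8–O bridge of a saturated 8-oxabicyclo[3.2.1]octan-3-one.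
4. Oxa-bridged tricycle ⇐ intramolecular furan–oxyallyl (4+3) cycloaddition forming C1–C5 and C8–C9; ring order: furan from the start, then the seven-membered ring and the cyclopentane together, oxygen bridge cut afterwards.
5. α-Chloro ketone ⇐ MeMgBr on an α-chloro-β-silyloxy Weinreb amide ⇐ chlorination and CBS reduction of a β-keto amide ⇐ propionamide aldol on the aldehyde from the organocatalytic Friedel–Crafts addition of 2-methylfuran to (E)-4-methylpent-2-enal (sets C4).

Key step: step 8

Assumption (step 1): the sense of induction is taken from the usual shielding model of this imidazolidinone, which points to the (2R,5R)-catalyst for the (R)-aldehyde; should analysis of the derived alcohol show the antipode, the (2S,5S)-catalyst is used instead.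

Assumption (C2): the temporary C2 carbinol is set as R so that its silyloxy group can point away from the furan in the compact cycloaddition geometry; C2 is oxidised in the last step, so this choice serves only the key step.

Remark: chlorine is introduced on a 1,3-dicarbonyl stage because regioselective enolisation of the methyl ketone towards the tertiary carbon C1 cannot be relied on and the furan excludes harsher chlorinating agents.

**Step 1**
Reactants: 1 2-methylfuran; 2 (E)-4-methylpent-2-enal
Product: 3 (3R)-4-methyl-3-(5-methylfuran-2-yl)pentanal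
Conditions: (2R,5R)-5-benzyl-2-tert-butyl-3-methylimidazolidin-4-one·TFA (20 mol %), 1 (3 equiv), CH2Cl2/i-PrOH, −40 °C
Reagents that add atoms: none
Why: Iminium-catalysed enantioselective Friedel–Crafts conjugate alkylation, in which the (E)-iminium ion of the enal is shielded on one face by the benzyl group and the free C5 position of 2-methylfuran attacks the β-carbon on the open face, which sets C4.

**Step 2**
Reactants: 3 (3R)-4-methyl-3-(5-methylfuran-2-yl)pentanal; 4 N-methoxy-N-methylpropanamide
Product: 6 (5R)-3-hydroxy-N-methoxy-N,2,6-trimethyl-5-(5-methylfuran-2-yl)heptanamide (diastereomer mixture at C2 and C3), via lithium amide enolate 5 (not isolated)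
Conditions: LDA, THF, −78 °C; then 3, −78 °C; aq. NH4Cl
Reagents that add atoms: none
Why: Lithium amide-enolate aldol addition to an unhindered aldehyde at −78 °C, where the Weinreb amide enolate is stable; the two new centres form as a mixture that steps 3–5 erase and reset.

**Step 3**
Reactants: 6 (5R)-3-hydroxy-N-methoxy-N,2,6-trimethyl-5-(5-methylfuran-2-yl)heptanamide
Product: 7 (5R)-N-methoxy-N,2,6-trimethyl-5-(5-methylfuran-2-yl)-3-oxoheptanamide
Conditions: Dess–Martin periodinane, CH2Cl2, 0 °C → rt
Reagents that add atoms: none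
Why: Dess–Martin oxidation of the secondary alcohol under near-neutral conditions that the furan tolerates should give the β-keto amide, with C4 untouched because it is not α to a carbonyl.

**Step 4**
Reactants: 7 (5R)-N-methoxy-N,2,6-trimethyl-5-(5-methylfuran-2-yl)-3-oxoheptanamide
Product: 8 (5R)-2-chloro-N-methoxy-N,2,6-trimethyl-5-(5-methylfuran-2-yl)-3-oxoheptanamide (both C2 epimers)
Conditions: NCS (1.05 equiv), Mg(ClO4)2 (cat.), EtOAc, 0 °C → rt, dark
Reagents that add atoms: N-chlorosuccinimide, O=C1CCC(=O)N1Cl
Why: Lewis-acid-catalysed electrophilic α-chlorination of a 1,3-dicarbonyl compound places chlorine only on the carbon flanked by both carbonyls (skeleton C1) and should be much faster than attack on the furan; both epimers form and both are usable.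

**Step 5**
Reactants: 8 (5R)-2-chloro-N-methoxy-N,2,6-trimethyl-5-(5-methylfuran-2-yl)-3-oxoheptanamide
Product: 9 (3R,5R)-2-chloro-3-hydroxy-N-methoxy-N,2,6-trimethyl-5-(5-methylfuran-2-yl)heptanamide (both C2 epimers)
Conditions: (S)-2-methyl-CBS-oxazaborolidine (20 mol %), catecholborane, toluene, −78 → −40 °C; MeOH, pH 7 buffer
Reagents that add atoms: none
Why: Corey–Bakshi–Shibata reduction, in which the ketone lies between a quaternary carbon (large) and a methylene (small), so the (S)-catalyst should deliver hydride under reagent control to give the (R)-carbinol (skeleton C2) in both chloride epimers, the amide and the tertiary chloride being inert to catecholborane at low temperature.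

**Step 6**
Reactants: 9 (3R,5R)-2-chloro-3-hydroxy-N-methoxy-N,2,6-trimethyl-5-(5-methylfuran-2-yl)heptanamide
Product: 10 (3R,5R)-3-[(tert-butyldimethylsilyl)oxy]-2-chloro-N-methoxy-N,2,6-trimethyl-5-(5-methylfuran-2-yl)heptanamide (both C2 epimers)
Conditions: TBSOTf, 2,6-lutidine, CH2Cl2, −78 → 0 °C
Reagents that add atoms: tert-butyldimethylsilyl trifluoromethanesulfonate, CC(C)(C)[Si](C)(C)OS(=O)(=O)C(F)(F)F
Why: Silylation of a hindered secondary alcohol with a silyl triflate and a base too weak to close the chlorohydrin to an epoxide.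

**Step 7**
Reactants: 10 (3R,5R)-3-[(tert-butyldimethylsilyl)oxy]-2-chloro-N-methoxy-N,2,6-trimethyl-5-(5-methylfuran-2-yl)heptanamide
Product: 11 (4R,6R)-4-[(tert-butyldimethylsilyl)oxy]-3-chloro-3,7-dimethyl-6-(5-methylfuran-2-yl)octan-2-one (both C3 epimers)
Conditions: MeMgBr (3 equiv), THF, 0 °C → rt; aq. NH4Cl
Reagents that add atoms: methylmagnesium bromide, C[Mg]Br
Why: Weinreb ketone synthesis, in which the Grignard reagent adds once to give a chelated tetrahedral intermediate that releases the methyl ketone only on work-up; the α-carbon has no hydrogen, so enolisation cannot compete.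

**Step 8**
Reactants: 11 (4R,6R)-4-[(tert-butyldimethylsilyl)oxy]-3-chloro-3,7-dimethyl-6-(5-methylfuran-2-yl)octan-2-one
Product: 13 (1S,2R,4R,5S,8R)-4-[(tert-butyldimethylsilyl)oxy]-5,8-dimethyl-2-(propan-2-yl)-11-oxatricyclo[6.2.1.0^{1,5}]undec-9-en-6-one, via oxyallyl cation 12 (not isolated)
Conditions: Et3N (3 equiv), CF3CH2OH (0.02 M), 0 °C → rt
Reagents that add atoms: none
Why: Triethylamine enolises the methyl ketone towards C9 and the ionising solvent assists loss of the tertiary chloride from C1 (both epimers converge), giving oxyallyl cation 12 (C9–C10–C1), which adds across the 2,5-positions of the tethered furan to form C1–C5 and C8–C9 in a concerted or fast stepwise (4+3) cycloaddition; the closest known reaction type is the intramolecular furan–oxyallyl cycloaddition of α-chloro ketones under amine/fluoro-alcohol conditions. The seven-membered carbocycle closes by the cycloaddition across the furan termini, and the cyclopentane closes in the exo mode because the tether C2–C3–C4 joins the cation terminus C1 to the furan carbon C5. C5 and C8 are set together by the furan face that reacts, which C4 controls: with C4–H turned towards the furan C6–H and the tether on the reacting face, the isopropyl group lies on the side of the ring oxygen and ends cis to the oxygen bridge. C1 is set by the topology of approach: the bulkier tether takes the position syn to the oxyallyl oxygen, and a compact arrangement (carbonyl carbon over C6/C7) then leaves the tether anti and the C1 methyl syn to the oxygen bridge, which is the cis ring fusion of the target. The step needs the compact rather than the extended arrangement (the extended one gives the C1 epimer with trans fusion) and attack on the correct furan face; the electron-rich 2,5-dialkylfuran, the tertiary cation terminus and the (R)-silyloxy group at C2 (its C–H can eclipse the oxyallyl C–O while the silyloxy group points away from the furan) favour this, but the cis-1,3 relation of the C1 methyl and the C4 isopropyl group across the new cyclopentane opposes it, so the ratio must be settled by experiment.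

**Step 9**
Reactants: 13 (1S,2R,4R,5S,8R)-4-[(tert-butyldimethylsilyl)oxy]-5,8-dimethyl-2-(propan-2-yl)-11-oxatricyclo[6.2.1.0^{1,5}]undec-9-en-6-one
Product: 14 (1S,2R,4R,5S,8S)-4-[(tert-butyldimethylsilyl)oxy]-5,8-dimethyl-2-(propan-2-yl)-11-oxatricyclo[6.2.1.0^{1,5}]undecan-6-one
Conditions: H2 (1 atm), 10 % Pd/C, EtOAc, rt
Reagents that add atoms: none
Why: Heterogeneous hydrogenation of the strained cis-disubstituted C6=C7 bridge alkene, which leaves the ketone and the silyl ether untouched and forms no stereocentre.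

**Step 10**
Reactants: 14 (1S,2R,4R,5S,8S)-4-[(tert-butyldimethylsilyl)oxy]-5,8-dimethyl-2-(propan-2-yl)-11-oxatricyclo[6.2.1.0^{1,5}]undecan-6-one
Product: 16 (1R,3R,3aS,8aS)-3-[(tert-butyldimethylsilyl)oxy]-8a-hydroxy-3a,6-dimethyl-1-(propan-2-yl)-2,3,3a,7,8,8a-hexahydroazulen-4(1H)-one, via trimethylsilyl ether enone 15 (not isolated)
Conditions: TMSOTf (1.3 equiv), Et3N, CH2Cl2, −78 → −20 °C; then 1 M HCl, THF, 0 °C
Reagents that add atoms: none
Why: Silyl-triflate-mediated β-elimination opening of an 8-oxabicyclo[3.2.1]octan-3-one (E1cB type), in which the ketone can enolise only towards C9 because C1 is quaternary, the enol silane expels the silylated bridge oxygen from C8 to give the C8=C9 enone with C5–OTMS, and brief mild acid frees the tertiary alcohol without touching the TBS ether; no stereocentre changes.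

**Step 11**
Reactants: 16 (1R,3R,3aS,8aS)-3-[(tert-butyldimethylsilyl)oxy]-8a-hydroxy-3a,6-dimethyl-1-(propan-2-yl)-2,3,3a,7,8,8a-hexahydroazulen-4(1H)-one
Product: 17 (1R,3R,3aS,4R,8aS)-3-[(tert-butyldimethylsilyl)oxy]-3a,6-dimethyl-1-(propan-2-yl)-1,2,3,3a,4,7,8,8a-octahydroazulene-4,8a-diol
Conditions: Me4NBH(OAc)3, MeCN/AcOH, −30 → 0 °C
Reagents that add atoms: none
Why: Evans–Saksena hydroxyl-directed reduction, in which the C5 hydroxyl exchanges onto boron and delivers hydride intramolecularly to the face of the C10 carbonyl that it occupies (1,2-reduction), giving the 1,3-anti diol with C10–OH trans to C5–OH and to the C1 methyl.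

**Step 12**
Reactants: 17 (1R,3R,3aS,4R,8aS)-3-[(tert-butyldimethylsilyl)oxy]-3a,6-dimethyl-1-(propan-2-yl)-1,2,3,3a,4,7,8,8a-octahydroazulene-4,8a-diol; 18 4-methoxybenzoyl chloride
Product: 19 (1R,3R,3aS,4R,8aS)-3-[(tert-butyldimethylsilyl)oxy]-8a-hydroxy-3a,6-dimethyl-1-(propan-2-yl)-1,2,3,3a,4,7,8,8a-octahydroazulen-4-yl 4-methoxybenzoate
Conditions: Et3N, DMAP (cat.), CH2Cl2, 0 °C → rt
Reagents that add atoms: none
Why: DMAP-catalysed acylation, selective for the secondary allylic alcohol because the tertiary C5 hydroxyl is not acylated under these conditions.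

**Step 13**
Reactants: 19 (1R,3R,3aS,4R,8aS)-3-[(tert-butyldimethylsilyl)oxy]-8a-hydroxy-3a,6-dimethyl-1-(propan-2-yl)-1,2,3,3a,4,7,8,8a-octahydroazulen-4-yl 4-methoxybenzoate
Product: 20 (1R,3R,3aR,4R,8aS)-3,8a-dihydroxy-3a,6-dimethyl-1-(propan-2-yl)-1,2,3,3a,4,7,8,8a-octahydroazulen-4-yl 4-methoxybenzoate
Conditions: HF·pyridine, pyridine/THF, 0 °C → rt
Reagents that add atoms: none
Why: Fluoride cleavage of the silyl ether under mildly acidic buffered conditions, which avoids the acyl migration and retro-aldol chemistry that a basic fluoride source could cause.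

**Step 14**
Reactants: 20 (1R,3R,3aR,4R,8aS)-3,8a-dihydroxy-3a,6-dimethyl-1-(propan-2-yl)-1,2,3,3a,4,7,8,8a-octahydroazulen-4-yl 4-methoxybenzoate
Product: 21 (1R,3aR,4R,8aS)-8a-hydroxy-3a,6-dimethyl-3-oxo-1-(propan-2-yl)-1,2,3,3a,4,7,8,8a-octahydroazulen-4-yl 4-methoxybenzoate (CNP0246512.1)
Conditions: Dess–Martin periodinane, CH2Cl2, 0 °C → rt
Reagents that add atoms: none
Why: Dess–Martin oxidation of the only secondary alcohol gives the C2 ketone under non-basic conditions, so the resulting β-hydroxy ketone should not undergo retro-aldol cleavage and the tertiary alcohol is inert.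

**Compound list**

1 | 2-methylfuran | Cc1ccco1 | starting material
2 | (E)-4-methylpent-2-enal | CC(C)/C=C/C=O | starting material
3 | (3R)-4-methyl-3-(5-methylfuran-2-yl)pentanal | O=CC[C@H](C(C)C)c1ccc(C)o1 | intermediate
4 | N-methoxy-N-methylpropanamide | CCC(=O)N(C)OC | starting material
5 | lithium (Z)-1-[methoxy(methyl)amino]prop-1-en-1-olate | C/C=C(\O[Li])N(C)OC | intermediate
6 | (5R)-3-hydroxy-N-methoxy-N,2,6-trimethyl-5-(5-methylfuran-2-yl)heptanamide (mixture at C2 and C3) | CON(C)C(=O)C(C)C(O)C[C@H](C(C)C)c1ccc(C)o1 | intermediate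
7 | (5R)-N-methoxy-N,2,6-trimethyl-5-(5-methylfuran-2-yl)-3-oxoheptanamide | CON(C)C(=O)C(C)C(=O)C[C@H](C(C)C)c1ccc(C)o1 | intermediate
8 | (5R)-2-chloro-N-methoxy-N,2,6-trimethyl-5-(5-methylfuran-2-yl)-3-oxoheptanamide (both C2 epimers) | CON(C)C(=O)C(C)(Cl)C(=O)C[C@H](C(C)C)c1ccc(C)o1 | intermediate
9 | (3R,5R)-2-chloro-3-hydroxy-N-methoxy-N,2,6-trimethyl-5-(5-methylfuran-2-yl)heptanamide (both C2 epimers) | CON(C)C(=O)C(C)(Cl)[C@H](O)C[C@H](C(C)C)c1ccc(C)o1 | intermediate
10 | (3R,5R)-3-[(tert-butyldimethylsilyl)oxy]-2-chloro-N-methoxy-N,2,6-trimethyl-5-(5-methylfuran-2-yl)heptanamide (both C2 epimers) | CON(C)C(=O)C(C)(Cl)[C@H](O[Si](C)(C)C(C)(C)C)C[C@H](C(C)C)c1ccc(C)o1 | intermediate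
11 | (4R,6R)-4-[(tert-butyldimethylsilyl)oxy]-3-chloro-3,7-dimethyl-6-(5-methylfuran-2-yl)octan-2-one (both C3 epimers) | CC(=O)C(C)(Cl)[C@H](O[Si](C)(C)C(C)(C)C)C[C@H](C(C)C)c1ccc(C)o1 | intermediate
12 | oxyallyl cation (zwitterion) from 11, C9–C10(O−)–C1(+) | C=C([O-])[C+](C)[C@H](O[Si](C)(C)C(C)(C)C)C[C@H](C(C)C)c1ccc(C)o1 | intermediate
13 | (1S,2R,4R,5S,8R)-4-[(tert-butyldimethylsilyl)oxy]-5,8-dimethyl-2-(propan-2-yl)-11-oxatricyclo[6.2.1.0^{1,5}]undec-9-en-6-one | O=C1C[C@]2(C)C=C[C@]3(O2)[C@@H](C(C)C)C[C@@H](O[Si](C)(C)C(C)(C)C)[C@]13C | intermediate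
14 | (1S,2R,4R,5S,8S)-4-[(tert-butyldimethylsilyl)oxy]-5,8-dimethyl-2-(propan-2-yl)-11-oxatricyclo[6.2.1.0^{1,5}]undecan-6-one | O=C1C[C@]2(C)CC[C@]3(O2)[C@@H](C(C)C)C[C@@H](O[Si](C)(C)C(C)(C)C)[C@]13C | intermediate
15 | (1R,3R,3aS,8aS)-3-[(tert-butyldimethylsilyl)oxy]-3a,6-dimethyl-1-(propan-2-yl)-8a-(trimethylsilyloxy)-2,3,3a,7,8,8a-hexahydroazulen-4(1H)-one | O=C1C=C(C)CC[C@]2(O[Si](C)(C)C)[C@@H](C(C)C)C[C@@H](O[Si](C)(C)C(C)(C)C)[C@]12C | intermediate
16 | (1R,3R,3aS,8aS)-3-[(tert-butyldimethylsilyl)oxy]-8a-hydroxy-3a,6-dimethyl-1-(propan-2-yl)-2,3,3a,7,8,8a-hexahydroazulen-4(1H)-one | O=C1C=C(C)CC[C@]2(O)[C@@H](C(C)C)C[C@@H](O[Si](C)(C)C(C)(C)C)[C@]12C | intermediate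
17 | (1R,3R,3aS,4R,8aS)-3-[(tert-butyldimethylsilyl)oxy]-3a,6-dimethyl-1-(propan-2-yl)-1,2,3,3a,4,7,8,8a-octahydroazulene-4,8a-diol | O[C@@H]1C=C(C)CC[C@]2(O)[C@@H](C(C)C)C[C@@H](O[Si](C)(C)C(C)(C)C)[C@]12C | intermediate
18 | 4-methoxybenzoyl chloride | COc1ccc(C(=O)Cl)cc1 | starting material
19 | (1R,3R,3aS,4R,8aS)-3-[(tert-butyldimethylsilyl)oxy]-8a-hydroxy-3a,6-dimethyl-1-(propan-2-yl)-1,2,3,3a,4,7,8,8a-octahydroazulen-4-yl 4-methoxybenzoate | COc1ccc(C(=O)O[C@@H]2C=C(C)CC[C@]3(O)[C@@H](C(C)C)C[C@@H](O[Si](C)(C)C(C)(C)C)[C@]23C)cc1 | intermediate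
20 | (1R,3R,3aR,4R,8aS)-3,8a-dihydroxy-3a,6-dimethyl-1-(propan-2-yl)-1,2,3,3a,4,7,8,8a-octahydroazulen-4-yl 4-methoxybenzoate | COc1ccc(C(=O)O[C@@H]2C=C(C)CC[C@]3(O)[C@@H](C(C)C)C[C@@H](O)[C@]23C)cc1 | intermediate
21 | (1R,3aR,4R,8aS)-8a-hydroxy-3a,6-dimethyl-3-oxo-1-(propan-2-yl)-1,2,3,3a,4,7,8,8a-octahydroazulen-4-yl 4-methoxybenzoate | COc1ccc(C(=O)O[C@@H]2C=C(C)CC[C@]3(O)[C@@H](C(C)C)CC(=O)[C@]23C)cc1 | target

**Step count and risks**

Total step count: 14. Longest linear sequence: 14 steps (1 or 2 to 21).

Steps most likely to fail: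

Step 8. The cation may close through the extended instead of the compact arrangement or on the other furan face, which gives diastereomers at C1 or at C5/C8. It may also be captured by trifluoroethanol or lose a proton before it cyclises. Fallback: change the type of cation. Ketone 11 is deprotonated at C9, the only acidic position, with LDA in the presence of chlorotrimethylsilane (THF, −78 °C) to give the 2-(trimethylsilyloxy)allyl chloride F1. This is ionised with zinc chloride in CH2Cl2 at −40 °C. The resulting 2-silyloxyallyl cation undergoes the same intramolecular (4+3) cycloaddition in a non-nucleophilic medium, and loss of the silyl group returns the route at ketone 13. The more electrophilic, non-zwitterionic cation cannot be intercepted by solvent and reacts through a different balance of compact and extended geometries.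

Step 10. The β-elimination may stall or revert by transannular re-addition of the C5 oxygen to C8, and over-silylation may lead to a dienol ether that reprotonates out of conjugation. Fallback: reverse the order of hydrogenation and bridge opening. Cycloadduct 13 is treated with TMSOTf/Et3N while the C6=C7 bond is still present. The elimination then gives the linearly conjugated silyloxy dienone F2; the extra conjugation drives the opening and the silyl ether blocks re-addition. Selective hydrogenation of the less substituted γ,δ-alkene (H2, RhCl(PPh3)3, benzene) gives silyl ether 15, which is hydrolysed to 16 as in the second operation of step 10.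

Step 11. Exchange of the hindered tertiary C5 hydroxyl onto boron may be too slow, so that hydride arrives without guidance, on the wrong face of C10 or in conjugate fashion. Fallback: a samarium-catalysed Evans–Tishchenko reduction. Hydroxy enone 16 is treated with acetaldehyde and catalytic SmI2 (THF, −10 °C). The hemiacetal formed at the C5 oxygen transfers its hydride intramolecularly to the same face of C10 and gives the anti-configured C5 acetate with free C10 alcohol F3. DIBAL-H (CH2Cl2, −78 °C) then removes the tertiary acetate and returns the route at diol 17.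

**Further compounds**

F1 | step 8 | tert-butyl{[(4R,6R)-3-chloro-3,7-dimethyl-6-(5-methylfuran-2-yl)-2-(trimethylsilyloxy)oct-1-en-4-yl]oxy}dimethylsilane (both C3 epimers) | C=C(O[Si](C)(C)C)C(C)(Cl)[C@H](O[Si](C)(C)C(C)(C)C)C[C@H](C(C)C)c1ccc(C)o1
F2 | step 10 | (1R,3R,3aS,8aS)-3-[(tert-butyldimethylsilyl)oxy]-3a,6-dimethyl-1-(propan-2-yl)-8a-(trimethylsilyloxy)-2,3,3a,8a-tetrahydroazulen-4(1H)-one | O=C1C=C(C)C=C[C@]2(O[Si](C)(C)C)[C@@H](C(C)C)C[C@@H](O[Si](C)(C)C(C)(C)C)[C@]12C
F3 | step 11 | (1R,3R,3aS,4R,8aS)-3-[(tert-butyldimethylsilyl)oxy]-4-hydroxy-3a,6-dimethyl-1-(propan-2-yl)-1,2,3,3a,4,7,8,8a-octahydroazulen-8a-yl acetate | O[C@@H]1C=C(C)CC[C@]2(OC(C)=O)[C@@H](C(C)C)C[C@@H](O[Si](C)(C)C(C)(C)C)[C@]12C
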